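The flask is read at 8.0 min. In the teal run, free monomer goes from 14.5% to 13.5% between 5.00 min and 10.0 min, yet monomer in chains falls from 41.4% to 22.6%.

| flask | free monomer | initiator | remark | time |
|---|---|---|---|---|
| teal | 0.44 M | 0.98 mol% | run made earlier |  |
| blue | 0.44 M | 1.5 mol% | run made earlier |  |
| red | 0.88 M | 0.7 mol% | run made earlier |  |
| flask | 0.44 M | 0.7 mol% |  | 8.0 min |

| run | time / min | monomer in chains / % | free monomer / % |
|---|---|---|---|
| teal | 0.833 | 29.5 | 52.0 |
| teal | 1.33 | 40.5 | 36.6 |
| teal | 2.50 | 46.9 | 20.0 |
| teal | 5.00 | 41.4 | 14.5 |
| teal | 10.0 | 22.6 | 13.5 |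
| blue | 2.00 | 53.8 | 20.8 |
| blue | 4.00 | 49.2 | 16.0 |
| blue | 6.00 | 40.2 | 15.2 |
| blue | 8.00 | 33.1 | 14.9 |
| blue | 10.0 | 24.5 | 14.9 |
| red | 0.833 | 49.8 | 35.7 |
| red | 1.33 | 61.3 | 20.0 |
| red | 2.50 | 67.0 | 9.9 |
| red | 5.00 | 63.3 | 8.3 |
| red | 10.0 | 52.6 | 8.5 |

(each reading ± 0.5 percentage points)

* average number of monomer units in a chain (chains begun, living or dead) at 8.0 min
* part of the free monomer that has reacted at 8.0 min

- the average divides the monomer in chains by the number of chains begun, living and dead together
- what was read earlier has a scatter of 0.5 percentage points, one standard deviation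
- the earlier runs do not show the number of chains; that part of a forecast is a guess

Read teal's last two rows against each other. Free monomer plus monomer in chains falls short of the charge by 44.1%, then by 63.9%. Free monomer moves by 1 percentage point there, so its curve can be replaced by its mean, 14.0%. That mean, times the interval, divided by the growth of the gap, gives the leak time 3.54 min: the time constant of a first-order loss, in which free monomer at a steady level sends its own amount into the gap each such time.

Red's same rows, at twice the concentration and with 0.7 mol% of initiator, read 4.00 min. Teal's whole curve, joined by chords, has the mean 23.2% and reads 3.63 min, so the mean costs little.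

My reckoning borrows teal's curve for the flask, though the flask carries less initiator. Up to 8.0 min the mean is 25.6%, the gap 57.9%, and monomer in chains 28.6%.

The forecast gives 42 (34 to 70) and 86.7% (85.5% to 87.8%), noting: “Efficiency below one would raise this, and the runs cannot show it”.

    free monomer + initiator → living end + monomer in chains (k = 0.250 L mol⁻¹ s⁻¹)
    2 initiator → spent initiator A (k = 1.30 L mol⁻¹ s⁻¹)
    free monomer → uncatalysed product (k = 0.00470 s⁻¹)
    initiator → spent initiator B (k = 0.0300 s⁻¹)
    monomer in chains + living end → free monomer + living end, rate k5*[living end] as long as [monomer in chains] is above zero (k = 0.330 s⁻¹)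
    free monomer + living end → monomer in chains + living end, rate k6*[living end]*[free monomer] (k = 4.00 L mol⁻¹ s⁻¹)

The flask gives 54.0 units and 87.4% reacted, with monomer in chains at 28.5% and living end at 0.00232 M. The forecast's average stands lower by a factor 1.29. The flask's gap is uncatalysed product. Now take the same flask read at 5.0 min. From then to 8.0 min, free monomer averages 13.2%, so the leak time adds 11 points. Uncatalysed product goes from 48.0% to 59.0%, a rise of 11 points. Living end reads 0.00232 M at 5.0 min as well, with monomer in chains at 38.1%, and the average there is 72.4.

(The runs are simulated with constants of no real substance, and the scatter is random.)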